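A closed, stirred vessel at one temperature joins starting material and coupling partner to target, and the spring flask must be judged at 10 min.

| flask | starting material | coupling partner | time |
|---|---|---|---|
| noon | 0.500 M | 0.400 M |  |
| autumn | 0.500 M | 1.20 M |  |
| summer | 1.00 M | 0.400 M |  |
| spring | 1.70 M | 0.400 M | 10 min |

- noon run (time / min: [target] / M): 0.44: 0.0092; 1.3: 0.0378; 2.6: 0.0790; 4.1: 0.1222; 5.8: 0.1668; 7.8: 0.2106; 10: 0.2503
- autumn run (time / min: [target] / M): 0.44: 0.0164; 1.3: 0.0456; 2.6: 0.1003; 4.1: 0.1542; 5.8: 0.2118; 7.8: 0.2665; 10: 0.3195
- summer run (time / min: [target] / M): 0.44: 0.0119; 1.3: 0.0484; 2.6: 0.1151; 4.1: 0.1746; 5.8: 0.2301; 7.8: 0.2866; 10: 0.3311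

(standard deviation of a reading: 0.002 M)

- Overall: starting material + coupling partner -> target.
- Constant volume, constant temperature.
- What is held in complexes is read along with the free species.
- "The second partner" is coupling partner.
- An order is taken over about fifteen percent of the charge, up and down.

1. the power of [coupling partner] that the first rate follows, about the charge of the noon run; measure it at two percent of starting material made into target
2. the power of [starting material] that the first rate follows, about the charge of the noon run; measure it at two percent of starting material made into target (one fixed amount of target, the same in the runs compared)
3. target in the spring run at 10 min, as a share of the starting material charged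

In the spring flask the coupling partner is the limiting reagent, its 0.400 M lying below the 1.70 M of starting material, and the summer flask shows the same shortage. At 10 min the summer flask reads 1.76 and the noon flask 0.983 on the partner clock, the natural logarithm of partner charged over partner left, with partner left taken as charge less target. Mean starting material over those runs rises from 0.375 M in noon to 0.834 M in summer, so the clock follows that mean with a power of about 0.727.

A first round for the spring flask scales the summer clock by the charges, giving 2.59 and 0.370 M of target. Put back, that amount makes the spring mean 1.52 M, so a second round gives a clock of 2.71, 0.373 M of target and a share of 22.0 %.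

The ladder for the spring flask follows from this reckoning. The partner lifetime reckoned for the spring flask, run time over clock, is 3.68 min. The lag, read as about 0.357 min in the summer flask, is shorter than that lifetime, which is shorter than the spring run, while the partner charge allows starting material in the spring flask, all its forms counted, to fall no lower than 1.30 M.

The forecast gave orders of 0.3 in partner and 0.5 in starting material and, “with the partner nearly consumed”, a share of 21.5 %, lower than this reckoning. The flask gives 0.39, 0.43 and 22.1 %.

    starting material ⇌ intermediate (0.7380 min⁻¹, 1.098 min⁻¹)
    intermediate + coupling partner → target (6.900 M⁻¹ min⁻¹)
    starting material + coupling partner ⇌ idle substrate-reagent adduct, settled at all times (1.240 M⁻¹)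
    2 starting material ⇌ idle substrate dimer, settled at all times (37.80 M⁻¹)

Through the 10 min of the spring flask, intermediate met coupling partner while the partner, adduct counted, fell from 0.400 M to 0.0250 M, which puts the clock at 2.77, or 1.57 times the summer reading, and starting material in all its forms by then stood at 1.32 M. In the autumn flask the same step ran with partner in excess, 1.20 M against 0.500 M, and when half of the starting material had turned, at 7.15 min, the clock read 0.234, against 0.983 for the noon flask at 10 min.

Readings and results are simulated for an exercise; scatter was added.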